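## Retrosynthetic overview

- **Late stage.** Removing the vanillate (C6–O), the epoxide (C8–C9) and the acetate (C2–O) leads back to 4β-hydroxydauca-7,9-diene-2,6-dione. Its C4 carbinol relays C2, C5, C6, C8 and C9 by hydride delivery, oxygen delivery and equilibration.
- **Key disconnection.** That dienedione is the unmasked form of a cycloheptatriene made from an aryl α-diazoketone by an intramolecular Buchner reaction. Retrosynthetically, C1–C5 and C1–C10 are cut and C5–C10 is rejoined, which returns the seven-membered ring to a benzene ring.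
- **Enabling feature.** In the ring C5–C6–C7–C8–C9–C10–C1, the oxygen at C6 and the methyl at C8 sit ortho and para to C5, so C5 to C10 is the ring of m-cresol. C1 is quaternary, methyl-bearing and next to the oxygenated C2, so it is the carbon of a 2-diazo-3-ketone. The 1,3-relation of O4 and O6 allows a temporary six-membered silylene ring.
- **Order of rings.** Benzene ring (bought), then the temporary dioxasiline ring. In the key step the cyclopentanone closes and the benzene ring grows to the seven-membered ring. The silylene ring is then removed and the epoxide is formed last.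
- **Early stage.** The diazoketone goes back to diazoethane and a β-silyloxy acid, then to an allyl carbinol, then to 2-hydroxy-4-methylisobutyrophenone (m-cresol plus isobutyryl chloride). C4 is the only centre set by an external chiral reagent.

Key step: step 6

**Numbering used (daucane).**
- C1 is the quaternary ring-fusion carbon bearing CH3.
- C2 is the acetoxy carbon and C3 is CH2.
- C4 is the carbinol carbon bearing isopropyl.
- C5 is the ring-fusion CH and C6 is the aroyloxy carbon.
- C7 is CH2, C8 (CH3) and C9 are the epoxide carbons, and C10 is CH2.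
- β is the face of the C1 methyl group and α is the opposite face.
- The target as read from the SMILES is 1β-CH3, 2α-OAc, 4β-OH (isopropyl α), 5α-H, 6α-aroyloxy, 8α,9α-epoxide, which is (1R,2S,4R,5S,6S,8R,9S).

**Assumption.** The (S,S)-configured allylchlorosilane of step 2 is taken to deliver the (R)-carbinol. If the sense of induction is the opposite, the equally available (R,R)-reagent is used and nothing else changes.

## Route

Step 1
Reactants: 1 m-cresol; 2 isobutyryl chloride
Product: 4 1-(2-hydroxy-4-methylphenyl)-2-methylpropan-1-one, via m-tolyl isobutyrate 3 (not isolated)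
Conditions: 2 (1.05 equiv), neat, 60 °C; then AlCl3 (1.5 equiv), 130 °C; ice/aq HCl
Reagents that add atoms: none
Why: O-acylation followed by a high-temperature Fries rearrangement, which under chelation control moves the acyl group to the free ortho position para to the methyl group and thereby fixes the ortho-oxygen/para-methyl pattern needed later.

Step 2
Reactants: 4 1-(2-hydroxy-4-methylphenyl)-2-methylpropan-1-one
Product: 6 (R)-2-(3-hydroxy-2-methylhex-5-en-3-yl)-5-methylphenol, via spirocyclic silyl diether 5 (not isolated)
Conditions: (S,S)-allylchlorosilane (1.5 equiv), CH2Cl2, 23–40 °C; then 1 M aq HCl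
Reagents that add atoms: (3aS,7aS)-2-allyl-1,3-bis(4-bromobenzyl)-2-chlorooctahydro-1H-benzo[d][1,3,2]diazasilole, C=CC[Si]1(Cl)N(Cc2ccc(Br)cc2)[C@H]2CCCC[C@@H]2N1Cc1ccc(Br)cc1 (allyl group in 6; silicon and diamine only in 5)
Why: Phenol-directed allylation of a 2-hydroxyaryl ketone with a strained chiral allylchlorosilane, in which the phenol displaces chloride, the liberated HCl raises the Lewis acidity of silicon, the ketone oxygen binds and the allyl group is passed on through a closed chair-like transition state whose diamine backbone differentiates the carbonyl faces and so sets C4, a mode that tolerates branched ketone substituents.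

Step 3
Reactants: 6 (R)-2-(3-hydroxy-2-methylhex-5-en-3-yl)-5-methylphenol
Product: 7 (R)-4-allyl-2,2-di-tert-butyl-4-isopropyl-7-methyl-4H-benzo[d][1,3,2]dioxasiline
Conditions: tBu2Si(OTf)2 (1.1 equiv), 2,6-lutidine (3 equiv), CH2Cl2, 0 °C to rt
Reagents that add atoms: di-tert-butylsilyl bis(trifluoromethanesulfonate), CC(C)(C)[Si](OS(=O)(=O)C(F)(F)F)(OS(=O)(=O)C(F)(F)F)C(C)(C)C
Why: Cyclic silylene formation from a 1,3-related phenol and tertiary alcohol, where the bis(triflate) silylates the phenol first and the hindered carbinol then closes the six-membered ring intramolecularly under buffered conditions that avoid ionisation of the benzylic C–O bond and leave C4 untouched.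

Step 4
Reactants: 7 (R)-4-allyl-2,2-di-tert-butyl-4-isopropyl-7-methyl-4H-benzo[d][1,3,2]dioxasiline
Product: 9 (R)-2-(2,2-di-tert-butyl-4-isopropyl-7-methyl-4H-benzo[d][1,3,2]dioxasilin-4-yl)acetic acid, via aldehyde 8 (not isolated)
Conditions: O3, CH2Cl2, −78 °C; Me2S; crude 8, NaClO2, NaH2PO4, 2-methyl-2-butene, tBuOH/H2O, 0 °C to rt
Reagents that add atoms: ozone, [O-][O+]=O; sodium chlorite, [Na+].[O-]Cl=O
Why: Ozonolysis of the only alkene, which is far more reactive toward ozone than the arene, followed by Pinnick oxidation in a buffered medium with a hypochlorite scavenger, conditions that the di-tert-butylsilylene ring and the benzylic C–O bond should survive.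

Step 5
Reactants: 9 (R)-2-(2,2-di-tert-butyl-4-isopropyl-7-methyl-4H-benzo[d][1,3,2]dioxasilin-4-yl)acetic acid
Product: 11 (R)-3-diazo-1-(2,2-di-tert-butyl-4-isopropyl-7-methyl-4H-benzo[d][1,3,2]dioxasilin-4-yl)butan-2-one, via acid chloride 10 (not isolated)
Conditions: Me2C=C(Cl)NMe2 (1.1 equiv), CH2Cl2, 0 °C; then CH3CHN2 (3 equiv, ethereal, freshly made from N-ethyl-N-nitrosourea and aq KOH), Et2O, −20 to 0 °C
Reagents that add atoms: diazoethane, CC=[N+]=[N-]; 1-chloro-N,N,2-trimethylprop-1-en-1-amine, CC(C)=C(Cl)N(C)C (chlorine only in 10)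
Why: Acylation of diazoethane by an acid chloride (the diazoketone synthesis of the Arndt–Eistert sequence), with the chloride made under neutral conditions by the α-chloroenamine so that no HCl meets the acid-labile tertiary benzylic C–O bond, and with a second equivalent of diazoethane taking up the HCl of the acylation.

Step 6
Reactants: 11 (R)-3-diazo-1-(2,2-di-tert-butyl-4-isopropyl-7-methyl-4H-benzo[d][1,3,2]dioxasilin-4-yl)butan-2-one
Product: 13 4β,6-(di-tert-butylsilanediyldioxy)dauca-5,7,9-trien-2-one (1β-methyl, 4α-isopropyl), via norcaradiene 12 (not isolated)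
Conditions: Rh2(OAc)4 (1 mol %), CH2Cl2, reflux, slow addition of 11 (high dilution)
Reagents that add atoms: none
Why: Loss of N2 from 11 at Rh2(OAc)4 gives an electrophilic keto carbenoid that adds across the C5–C10 bond of the arene (the ipso carbon and its unsubstituted ortho neighbour) to give norcaradiene 12, whose disrotatory 6π electrocyclic opening breaks C5–C10 and so inserts C1 into the benzene ring, which thereby becomes the seven-membered ring. The closest known reaction type is the intramolecular Buchner reaction of 2-diazo-5-arylalkan-3-ones, which gives 8a-methyl-3,8a-dihydroazulen-1(2H)-ones. The cyclopentanone closes by a [2+1] addition in which the three-atom arm C2–C3–C4 brings C1 onto C5, the cyclopropane is transient, and the seven-membered ring arises by one-carbon expansion of the six-membered one. C1 is the only new stereocentre that persists and it is controlled by C4: the dioxasiline ring holds O4 in the arene plane on the C6 side, so the ketone arm and the isopropyl group stand on opposite faces, the arm can reach only its own face, and the obligatory cis fusion of the bicyclo[3.1.0]hexanone in 12 leaves the C1 methyl syn to O4 and anti to isopropyl. Site selectivity for C5–C10 over C5–C6 follows from the same ring, which fills the C6 side and tilts the arm toward C10, while chemoselectivity over 1,5-insertion into the isopropyl methine C–H and over 1,2-hydride shift from the methyl group rests on the electron-rich pre-organised arene, the acetate ligands and slow addition. In one operation the step makes two C–C bonds, both carbocycles in their final size and the quaternary centre, and it leaves oxygen at C2, C4 and C6 and a C7–C10 diene from which the C8–C9 alkene is drawn.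

Step 7
Reactants: 13 4β,6-(di-tert-butylsilanediyldioxy)dauca-5,7,9-trien-2-one
Product: 15 4β-hydroxy-5αH-dauca-7,9-diene-2,6-dione, via trienol 14 (not isolated)
Conditions: HF·pyridine, pyridine/THF, 0 °C
Reagents that add atoms: none
Why: Cleavage of both Si–O bonds by buffered fluoride frees the C4 carbinol and trienol 14, which ketonises by protonation at C5 to the linearly conjugated cyclohepta-2,4-dienone (favoured over its bicyclic valence isomers as in eucarvone-type dienones), and C5 is set under equilibrating conditions, the 5α-H epimer being preferred because it puts C6 trans to the isopropyl group and lets the 4β-OH hydrogen-bond to the C6 carbonyl.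

Step 8
Reactants: 15 4β-hydroxy-5αH-dauca-7,9-diene-2,6-dione
Product: 16 2α,4β-dihydroxy-5αH-dauca-7,9-dien-6-one
Conditions: Me4NBH(OAc)3 (1.5 equiv), MeCN/AcOH 1:1, −30 °C; aq Rochelle salt
Reagents that add atoms: none
Why: Evans–Saksena hydroxyl-directed reduction, in which the 4β-alkoxy(diacetoxy)borohydride delivers hydride across the β face of the five-membered ring to C2 and gives the 1,3-anti 2α-alcohol against the bias of the neighbouring angular methyl, the saturated cyclopentanone being intrinsically more electrophilic than the doubly vinylogous C6 dienone.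

Step 9
Reactants: 16 2α,4β-dihydroxy-5αH-dauca-7,9-dien-6-one
Product: 17 2α-acetoxy-4β-hydroxy-5αH-dauca-7,9-dien-6-one
Conditions: Ac2O, pyridine, DMAP (cat), CH2Cl2, 0 °C to rt
Reagents that add atoms: acetic anhydride, CC(=O)OC(C)=O
Why: DMAP-catalysed acetylation of the only secondary alcohol, the hindered tertiary 4β-OH staying free under these mild conditions and no stereocentre being touched.

Step 10
Reactants: 17 2α-acetoxy-4β-hydroxy-5αH-dauca-7,9-dien-6-one
Product: 18 2α-acetoxy-4β-hydroxy-5αH-dauc-8-en-6-one
Conditions: (η6-naphthalene)Cr(CO)3 (20 mol %), H2 (50 atm), THF, 40 °C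
Reagents that add atoms: none
Why: 1,4-Hydrogenation of an s-cis 1,3-diene by an arene chromium tricarbonyl catalyst, as known for conjugated dienes and dienoates, which adds hydrogen to the diene termini C7 and C10 and leaves the cis C8–C9 alkene, while the ring enone is s-trans and therefore not a substrate and ketone, ester and alcohol are tolerated.

Step 11
Reactants: 18 2α-acetoxy-4β-hydroxy-5αH-dauc-8-en-6-one
Product: 19 2α-acetoxy-5αH-dauc-8-ene-4β,6α-diol
Conditions: Me4NBH(OAc)3 (3 equiv), MeCN/AcOH 1:1, −30 to −10 °C; aq Rochelle salt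
Reagents that add atoms: none
Why: A second Evans–Saksena reduction, in which the same 4β-carbinol, cis to C6 on the five-membered ring, delivers hydride through a six-membered transition state to the β face of the C6 carbonyl and gives the 1,3-anti 6α-alcohol at a temperature and acidity that should not move the β,γ-alkene.

Step 12
Reactants: 19 2α-acetoxy-5αH-dauc-8-ene-4β,6α-diol
Product: 20 2α-acetoxy-8α,9α-epoxy-5αH-daucane-4β,6α-diol
Conditions: VO(acac)2 (5 mol %), tBuOOH (decane, 1.5 equiv), CH2Cl2, 0 °C to rt
Reagents that add atoms: tert-butyl hydroperoxide, CC(C)(C)OO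
Why: Hydroxyl-directed vanadium-catalysed epoxidation of a homoallylic alcohol, in which the 6α-alkoxide carries the vanadium peroxide to the α face of the only alkene and sets C8 and C9 syn to O6, the β face being screened in addition by the C1 methyl group.

Step 13
Reactants: 20 2α-acetoxy-8α,9α-epoxy-5αH-daucane-4β,6α-diol; 21 4-(benzyloxy)-3-methoxybenzoic acid
Product: 22 2α-acetoxy-6α-[4-(benzyloxy)-3-methoxybenzoyloxy]-8α,9α-epoxy-5αH-daucan-4β-ol
Conditions: DCC, DMAP, CH2Cl2, rt
Reagents that add atoms: none
Why: Steglich esterification of the only secondary alcohol with retention at C6 because the C–O bond is not touched, under non-acidic conditions that spare the epoxide and leave the tertiary 4β-OH unacylated.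

Step 14
Reactants: 22 2α-acetoxy-6α-[4-(benzyloxy)-3-methoxybenzoyloxy]-8α,9α-epoxy-5αH-daucan-4β-ol
Product: 23 2α-acetoxy-8α,9α-epoxy-6α-(4-hydroxy-3-methoxybenzoyloxy)-5αH-daucan-4β-ol (CNP0241679.3)
Conditions: H2 (1 atm), Pd/C (10 wt %), EtOAc, rt
Reagents that add atoms: none
Why: Hydrogenolysis of the benzyl aryl ether under neutral conditions, with no alkene left in the molecule and with the trialkyl epoxide, both esters and the tertiary alcohol inert.

## Compound list

1 | m-cresol (3-methylphenol) | Cc1cccc(O)c1 | starting material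
2 | isobutyryl chloride | CC(C)C(=O)Cl | starting material
3 | m-tolyl isobutyrate | CC(C)C(=O)Oc1cccc(C)c1 | intermediate
4 | 1-(2-hydroxy-4-methylphenyl)-2-methylpropan-1-one | CC(C)C(=O)c1ccc(C)cc1O | intermediate
5 | spirocyclic silyl diether (silicon bound to the phenol O, the new carbinol O and both diamine N) | C=CC[C@@]1(C(C)C)c2ccc(C)cc2O[Si]2(O1)N(Cc1ccc(Br)cc1)[C@H]1CCCC[C@@H]1N2Cc1ccc(Br)cc1 | intermediate
6 | (R)-2-(3-hydroxy-2-methylhex-5-en-3-yl)-5-methylphenol | C=CC[C@@](O)(C(C)C)c1ccc(C)cc1O | intermediate
7 | (R)-4-allyl-2,2-di-tert-butyl-4-isopropyl-7-methyl-4H-benzo[d][1,3,2]dioxasiline | C=CC[C@@]1(C(C)C)c2ccc(C)cc2O[Si](C(C)(C)C)(C(C)(C)C)O1 | intermediate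
8 | (R)-2-(2,2-di-tert-butyl-4-isopropyl-7-methyl-4H-benzo[d][1,3,2]dioxasilin-4-yl)acetaldehyde | O=CC[C@@]1(C(C)C)c2ccc(C)cc2O[Si](C(C)(C)C)(C(C)(C)C)O1 | intermediate
9 | (R)-2-(2,2-di-tert-butyl-4-isopropyl-7-methyl-4H-benzo[d][1,3,2]dioxasilin-4-yl)acetic acid | OC(=O)C[C@@]1(C(C)C)c2ccc(C)cc2O[Si](C(C)(C)C)(C(C)(C)C)O1 | intermediate
10 | (R)-2-(2,2-di-tert-butyl-4-isopropyl-7-methyl-4H-benzo[d][1,3,2]dioxasilin-4-yl)acetyl chloride | O=C(Cl)C[C@@]1(C(C)C)c2ccc(C)cc2O[Si](C(C)(C)C)(C(C)(C)C)O1 | intermediate
11 | (R)-3-diazo-1-(2,2-di-tert-butyl-4-isopropyl-7-methyl-4H-benzo[d][1,3,2]dioxasilin-4-yl)butan-2-one | CC(=[N+]=[N-])C(=O)C[C@@]1(C(C)C)c2ccc(C)cc2O[Si](C(C)(C)C)(C(C)(C)C)O1 | intermediate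
12 | norcaradiene valence isomer of 13 (cyclopropane C1–C5–C10, diene C6=C7–C8=C9) | C[C@@]12C(=O)C[C@]3(C(C)C)O[Si](C(C)(C)C)(C(C)(C)C)OC4=CC(C)=C[C@H]1[C@@]234 | intermediate
13 | 4β,6-(di-tert-butylsilanediyldioxy)dauca-5,7,9-trien-2-one (1β-methyl, 4α-isopropyl) | C[C@@]12C=CC(C)=CC3=C1[C@](C(C)C)(CC2=O)O[Si](C(C)(C)C)(C(C)(C)C)O3 | intermediate
14 | 4β,6-dihydroxydauca-5,7,9-trien-2-one (trienol) | C[C@@]12C=CC(C)=CC(O)=C1[C@](O)(C(C)C)CC2=O | intermediate
15 | 4β-hydroxy-5αH-dauca-7,9-diene-2,6-dione | O=C1C=C(C)C=C[C@@]2(C)C(=O)C[C@@](O)(C(C)C)[C@H]12 | intermediate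
16 | 2α,4β-dihydroxy-5αH-dauca-7,9-dien-6-one | O=C1C=C(C)C=C[C@@]2(C)[C@@H](O)C[C@@](O)(C(C)C)[C@H]12 | intermediate
17 | 2α-acetoxy-4β-hydroxy-5αH-dauca-7,9-dien-6-one | O=C1C=C(C)C=C[C@@]2(C)[C@@H](OC(C)=O)C[C@@](O)(C(C)C)[C@H]12 | intermediate
18 | 2α-acetoxy-4β-hydroxy-5αH-dauc-8-en-6-one | O=C1CC(C)=CC[C@@]2(C)[C@@H](OC(C)=O)C[C@@](O)(C(C)C)[C@H]12 | intermediate
19 | 2α-acetoxy-5αH-dauc-8-ene-4β,6α-diol | O[C@H]1CC(C)=CC[C@@]2(C)[C@@H](OC(C)=O)C[C@@](O)(C(C)C)[C@H]12 | intermediate
20 | 2α-acetoxy-8α,9α-epoxy-5αH-daucane-4β,6α-diol | O[C@H]1C[C@@]2(C)O[C@H]2C[C@@]2(C)[C@@H](OC(C)=O)C[C@@](O)(C(C)C)[C@H]12 | intermediate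
21 | 4-(benzyloxy)-3-methoxybenzoic acid | COc1cc(C(=O)O)ccc1OCc1ccccc1 | starting material
22 | 2α-acetoxy-6α-[4-(benzyloxy)-3-methoxybenzoyloxy]-8α,9α-epoxy-5αH-daucan-4β-ol | COc1cc(C(=O)O[C@H]2C[C@@]3(C)O[C@H]3C[C@@]3(C)[C@@H](OC(C)=O)C[C@@](O)(C(C)C)[C@H]23)ccc1OCc1ccccc1 | intermediate
23 | 2α-acetoxy-8α,9α-epoxy-6α-(4-hydroxy-3-methoxybenzoyloxy)-5αH-daucan-4β-ol, (1R,2S,4R,5S,6S,8R,9S) | COc1cc(C(=O)O[C@H]2C[C@@]3(C)O[C@H]3C[C@@]3(C)[C@@H](OC(C)=O)C[C@@](O)(C(C)C)[C@H]23)ccc1O | target

## Step count and risks

Total step count: 14. Longest linear sequence: 14 steps (1 to 23).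

**Step 6 (key step).**
- Risk: the carbenoid may be diverted before it reaches the arene, either by 1,2-hydride shift from the adjacent methyl group or by insertion into the isopropyl methine C–H. The cycloheptatriene may also re-aromatise by cyclopropane cleavage on acidic surfaces.
- Fallback: it sets out from 10 and comes back at 13, and the angular methyl is brought in by enolate alkylation instead of by the carbene.
- Acid chloride 10 is acylated with diazomethane to the terminal diazoketone F1. This substrate class has the broadest Buchner precedent and has no hydrogen that can migrate to the carbene carbon.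
- Rh2(OAc)4 then gives, under the same tether control, the angular C1–H trienone F2.
- The C1–H of F2 is α to the ketone and doubly allylic. It is removed with LiHMDS (THF, −78 °C), and the enolate is methylated with MeI on the face anti to the isopropyl group to give 13.

**Step 8.**
- Risk: hydride may be delivered to the wrong carbonyl (C6), or both may be reduced. Ligand exchange at the hindered tertiary carbinol may be slow, which leads to undirected attack from the α face. The doubly β-hydroxy ketone may also dehydrate in the acidic medium.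

**Step 10.**
- Risk: the zerovalent chromium catalyst may be sequestered as a stable η6 complex of the trienol tautomer. Uptake may be sluggish at the diene terminus next to the quaternary centre. The β,γ-alkene may migrate into conjugation.
- Fallback: it sets out from 17 and comes back at 18 with no new compound, and replaces catalytic hydrogen addition by electron transfer.
- Divalent samarium (SmI2, THF/H2O, −78 °C) reduces the dienone to its extended dienolate with protonation at the δ-carbon C10.
- Kinetic protonation of that dienolate at the α-carbon C7 gives the deconjugated C8–C9 alkene, as known for 2,4-dienoates and related vinylogous acceptors.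

## Further compounds

F1 | step 6 | (R)-1-diazo-3-(2,2-di-tert-butyl-4-isopropyl-7-methyl-4H-benzo[d][1,3,2]dioxasilin-4-yl)propan-2-one | [N-]=[N+]=CC(=O)C[C@@]1(C(C)C)c2ccc(C)cc2O[Si](C(C)(C)C)(C(C)(C)C)O1
F2 | step 6 | C1-demethyl analogue of 13 (angular hydrogen at C1) | O=C1C[C@]2(C(C)C)O[Si](C(C)(C)C)(C(C)(C)C)OC3=C2[C@H]1C=CC(C)=C3
F0 | step 10 | none | none
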